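The pitfall in repeating this series is to believe the highest winter reading: 2.6% of target from a partner charge that allows 0.870% if each partner makes one target. The last winter reading stands 0.73 percentage points above that line, inside the scatter of 1 point, so I take one target per partner.

in all of them: starting material 25 mM

| flask | coupling partner | solid rival reagent | remark | time |
|---|---|---|---|---|
| winter | 0.0087 equiv | 1.2 equiv | run made earlier |  |
| spring | 1.1 equiv | 1.2 equiv | run made earlier |  |
| amber | 0.0120 equiv | 1.20 equiv |  | 20 min |
| blue | 0.0400 equiv | 1.20 equiv |  | 20 min |
| green | 0.120 equiv | 1.20 equiv |  | 20 min |
| grey | 0.300 equiv | 1.20 equiv |  | 20 min |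
| teal | 1.00 equiv | 1.20 equiv |  | 20 min |

| run | time / min | target / % |
|---|---|---|
| winter | 0.833 | 0.1 |
| winter | 2.00 | 0.7 |
| winter | 4.00 | 2.6 |
| winter | 10.0 | 1.6 |
| spring | 2.50 | 80.2 |
| spring | 5.00 | 84.6 |
| spring | 8.00 | 83.9 |
| spring | 10.0 | 81.9 |

(readings scatter by 1 percentage point)
- at the start none of the solid rival reagent is in solution
- a reading or a percentage of target counts all its forms, free or not
- "hardly changes" means that all values lie within two and a half points (for a concentration: within two and a half percent of the largest)
- amount of target at the end, in percent of the starting material charged for amber, blue, green, grey, teal, in this order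
- the shape of the row from first to last (rises, then falls / falls all the way / hardly changes / falls, then rises / rises all the way)

I follow one molecule of starting material to its fork, where it meets partner or rival reagent. If the rival's pull stays steady, its chance of becoming target is b/(b+g). Here b is the partner left, as a fraction of the starting material charged, and g is the even-odds level, the partner level at which both paths are equally likely. Summed over a run, side product equals g times the logarithm of partner charged over partner left.

The spring readings average 82.7% target, which leaves 17.3% for the other path and 0.274 of partner. So the even-odds level 0.125 is my one number.

By my reckoning the partner is the limiting reagent in amber, blue, green and grey. Even grey keeps 0.364% of its partner, so I expect 1.20%, 4.00%, 12.0% and 29.9%. In teal, partner left equals side product, and a share of 20.0% returns 20.1%, so I expect 80.0% target. One number serves if the rival's pull stays steady, yet the solid rival reagent starts undissolved, and these readings never show the rival reagent. That is what to watch.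

The forecast gives 1.8%, 6%, 17%, 38% and 81%, so that the row rises all the way, and says “the row rises throughout”; its points for amber, blue, green and grey stand above mine.

The flasks give 1.20%, 4.00%, 12.0%, 30.0% and 81.7%, and the row rises all the way.

    starting material + coupling partner → target (k = 1.10 L mol⁻¹ s⁻¹)
    starting material + rival reagent → side product (k = 3.30 L mol⁻¹ s⁻¹)
    solid rival reagent ⇌ rival reagent, rate k3*(cs3 - [rival reagent]) while solid is left; crystals form when [rival reagent] > cs3 (solubility = 8.80 mM, k = 0.00380 s⁻¹)
    crystals ⇌ target, rate k4*(cs4 - [target]) while solid is left; crystals form when [target] > cs4 (solubility = 14.0 mM, k = 0.0890 s⁻¹)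

From teal's 18.3% of partner left, g gives 21.1% side product, and the flask holds 18.3%. On grey, g gives 29.9% target, and the flask holds 30.0%. Teal shows why the even-odds level stays this low: the low solubility of the rival reagent, which also sets how fast it dissolves, keeps the rival path back. With that taken away, teal's target falls from 81.7% to 28.8%.

The numbers in the tables are calculated for an exercise.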